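The three sesquiterpene units are the same 15-hydroxydrim-8(12)-en-11-yl isocitrate ether, so one monomer is made and esterified twice. Everything rests on unzipping its rings A and B to an acyclic chain. That chain holds an (R)-2-methyl-2-alkyloxirane (C4, C15), the E C5=C10 alkene, and a C8=C9 allylsilane whose C11 is still a primary allylic carbon, where the isocitrate ether is easy to forge. The key step exploits that C15–OH hangs on quaternary C4 and that the ring B methylene C8=C12 is homoallylic to O11. One Lewis acid operation closes ring A, then ring B as the last ring of the route, sets C4, C5, C9 and C10, and frees the 15-OH for oligomerisation.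

Key step: step 13

Remark: drimane numbers (C1–C15) are used for the sesquiterpene carbons at every stage. Primed numbers are used for isocitrate (C1′ ester on the oxygenated C2′, C6′ carboxyl on C3′, C5′ carboxyl on C4′H2). Unit A carries the free C6′ acid, and unit C carries the free 15-OH. "Triflyloxy" means CF3SO2O. Metal alkoxides and carboxylate salts that are only protonated at work-up carry no number.

Step 1
Reactants: 1 geranyl bromide; 2 methyl acetoacetate
Product: 4 methyl (6E)-7,11-dimethyl-3-oxododeca-6,10-dienoate, via acetoacetate dianion 3 (not isolated)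
Conditions: 2, NaH, THF, 0 °C; n-BuLi, 0 °C; then 1, 0 °C → rt; 1 M HCl
Reagents that add atoms: sodium hydride [Na+].[H-] and n-butyllithium [Li]CCCC (counter-ions of 3 only)
Why: γ-Alkylation of the acetoacetate dianion, in which the more basic terminal carbanion displaces the primary allylic bromide by SN2 without touching the E alkene and so installs C7, C8, C9 and C11 at once.

Step 2
Reactants: 4 methyl (6E)-7,11-dimethyl-3-oxododeca-6,10-dienoate
Product: 5 methyl (2Z,6E)-7,11-dimethyl-3-(triflyloxy)dodeca-2,6,10-trienoate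
Conditions: Tf2O, sat. aq. LiOH, hexanes, 5 °C
Reagents that add atoms: trifluoromethanesulfonic anhydride O=S(=O)(OS(=O)(=O)C(F)(F)F)C(F)(F)F
Why: O-Sulfonylation of the lithium-chelated Z enolate of the β-keto ester places OTf cis to the ester, so C7 lies trans to C11 as the later chair closure requires.

Step 3
Reactants: 5 methyl (2Z,6E)-7,11-dimethyl-3-(triflyloxy)dodeca-2,6,10-trienoate
Product: 6 methyl (2Z,6E,10E)-12-hydroxy-7,11-dimethyl-3-(triflyloxy)dodeca-2,6,10-trienoate
Conditions: SeO2 (cat.), t-BuOOH, salicylic acid (cat.), CH2Cl2, 0 °C → rt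
Reagents that add atoms: tert-butyl hydroperoxide CC(C)(C)OO
Why: Catalytic SeO2 allylic hydroxylation (ene reaction, then [2,3]-sigmatropic shift) attacks the most electron-rich terminal trisubstituted alkene at its E methyl group, while the internal alkene is more hindered and the triflyloxy enoate is deactivated.

Step 4
Reactants: 6 methyl (2Z,6E,10E)-12-hydroxy-7,11-dimethyl-3-(triflyloxy)dodeca-2,6,10-trienoate
Product: 7 methyl (2Z,6E)-9-[(2S,3S)-3-(hydroxymethyl)-3-methyloxiran-2-yl]-7-methyl-3-(triflyloxy)nona-2,6-dienoate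
Conditions: Ti(OiPr)4 (cat.), L-(+)-diethyl tartrate (cat.), t-BuOOH, 4 Å MS, CH2Cl2, −20 °C
Reagents that add atoms: tert-butyl hydroperoxide CC(C)(C)OO
Why: Katsuki–Sharpless asymmetric epoxidation touches only the allylic alcohol alkene, and L-(+)-tartrate delivers oxygen to the face that gives the (2S,3S)-epoxy alcohol, which fixes the C4–O stereocentre.

Step 5
Reactants: 7 methyl (2Z,6E)-9-[(2S,3S)-3-(hydroxymethyl)-3-methyloxiran-2-yl]-7-methyl-3-(triflyloxy)nona-2,6-dienoate
Product: 8 (2Z,6E,11R)-1,11,12-trihydroxy-7,11-dimethyldodeca-2,6-dien-3-yl triflate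
Conditions: i-Bu2AlH (excess), CH2Cl2, −78 °C → rt; aq. potassium sodium tartrate
Reagents that add atoms: none
Why: i-Bu2AlH reduces the enoate 1,2 to the allylic alcohol and opens the 2,3-epoxy alcohol reductively to the 1,2-diol by hydride attack at the secondary carbon C3 (C4 is quaternary and deactivated by the neighbouring aluminium alkoxide), so the C4–O bond keeps its configuration and the enol triflate is inert.

Step 6
Reactants: 8 (2Z,6E,11R)-1,11,12-trihydroxy-7,11-dimethyldodeca-2,6-dien-3-yl triflate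
Product: 10 (2Z,6E)-1-hydroxy-7-methyl-10-[(2R)-2-methyloxiran-2-yl]deca-2,6-dien-3-yl triflate, via monotosylate 9 (not isolated)
Conditions: TsCl, Et3N, Bu2SnO (cat.), CH2Cl2, rt; then K2CO3, MeOH, 0 °C
Reagents that add atoms: 4-toluenesulfonyl chloride Cc1ccc(cc1)S(=O)(=O)Cl (carried by 9 only)
Why: Stannylene-acetal-catalysed sulfonylation picks the primary hydroxyl of the 1,2-diol over the isolated allylic hydroxyl, and the tertiary alkoxide then closes the oxirane by 3-exo-tet Williamson displacement at C15 without touching C4.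

Step 7
Reactants: 10 (2Z,6E)-1-hydroxy-7-methyl-10-[(2R)-2-methyloxiran-2-yl]deca-2,6-dien-3-yl triflate
Product: 12 (2Z,6E)-1-bromo-7-methyl-10-[(2R)-2-methyloxiran-2-yl]deca-2,6-dien-3-yl triflate, via allylic mesylate 11 (not isolated)
Conditions: MsCl, Et3N, THF, −40 °C; then LiBr, THF, 0 °C
Reagents that add atoms: lithium bromide [Li+].[Br-]; methanesulfonyl chloride CS(=O)(=O)Cl (carried by 11 only)
Why: Mesylation followed by SN2 displacement with bromide at low temperature converts the primary allylic alcohol without allylic transposition, under conditions that isolated oxiranes and enol triflates survive.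

Step 8
Reactants: 13 (R)-2,2-dimethyl-5-oxo-1,3-dioxolane-4-acetic acid
Product: 14 2-(trimethylsilyl)ethyl [(4R)-2,2-dimethyl-5-oxo-1,3-dioxolan-4-yl]acetate
Conditions: Me3SiCH2CH2OH, DIC, DMAP (cat.), CH2Cl2, 0 °C → rt
Reagents that add atoms: 2-(trimethylsilyl)ethanol C[Si](C)(C)CCO
Why: Steglich esterification of the only free carboxyl group, the α-hydroxy acid being masked in the dioxolanone, so the stereocentre is untouched.

Step 9
Reactants: 14 2-(trimethylsilyl)ethyl [(4R)-2,2-dimethyl-5-oxo-1,3-dioxolan-4-yl]acetate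
Product: 15 1-methyl 4-[2-(trimethylsilyl)ethyl] (2R)-malate
Conditions: MeOH, p-TsOH·H2O (cat.), rt
Reagents that add atoms: methanol CO
Why: Acid-catalysed methanolysis of the acylal-type dioxolanone carbonyl, which is far more electrophilic than the silylethyl ester, releases acetone and gives the C1′ methyl ester and the free C2′ hydroxyl with retention.

Step 10
Reactants: 15 1-methyl 4-[2-(trimethylsilyl)ethyl] (2R)-malate; 16 tert-butyl bromoacetate
Product: 18 1′-methyl 6′-[2-(trimethylsilyl)ethyl] 5′-tert-butyl (2′R,3′S)-isocitrate, via dilithium alkoxide enolate 17 (not isolated)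
Conditions: LiN(iPr)2 (2.2 equiv), THF, −78 → −20 °C; 16, −78 °C; AcOH quench
Reagents that add atoms: lithium diisopropylamide [Li+].CC(C)[N-]C(C)C (counter-ions of 17 only)
Why: Fráter–Seebach alkylation, in which the chelated lithium alkoxide enolate is alkylated anti to the C2′ oxygen substituent and so sets C3′ as S (the natural threo series), while the tert-butyl ester resists lactonisation by the alkoxide.

Step 11
Reactants: 12 (2Z,6E)-1-bromo-7-methyl-10-[(2R)-2-methyloxiran-2-yl]deca-2,6-dien-3-yl triflate; 18 1′-methyl 6′-[2-(trimethylsilyl)ethyl] 5′-tert-butyl (2′R,3′S)-isocitrate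
Product: 19 2′-O-{(2Z,6E)-7-methyl-10-[(2R)-2-methyloxiran-2-yl]-3-(triflyloxy)deca-2,6-dienyl} ether of 18
Conditions: Ag2O, 4 Å MS, Et2O/CH2Cl2, dark, rt
Reagents that add atoms: none
Why: Silver-oxide-promoted Williamson etherification, in which halophilic activation of the primary allylic bromide allows SN2 O-alkylation under nearly neutral conditions, so C2′ and C3′ are not epimerised and the fully substituted, electron-poor C8 blocks SN2′ attack.

Step 12
Reactants: 19 2′-O-{(2Z,6E)-7-methyl-10-[(2R)-2-methyloxiran-2-yl]-3-(triflyloxy)deca-2,6-dienyl} ether of 18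
Product: 20 2′-O-{(2Z,6E)-7-methyl-10-[(2R)-2-methyloxiran-2-yl]-3-[(trimethylsilyl)methyl]deca-2,6-dienyl} ether of 18
Conditions: Me3SiCH2MgCl, ZnCl2, THF, 0 °C; then 19, Pd(PPh3)4 (cat.), THF, rt
Reagents that add atoms: (trimethylsilyl)methylmagnesium chloride C[Si](C)(C)C[Mg]Cl
Why: Negishi coupling, in which oxidative addition of zerovalent palladium into the C8–OTf bond and transfer of the β-hydrogen-free silylmethyl group proceed with retention of alkene geometry, and the organozinc reagent tolerates the esters and the oxirane.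

Step 13
Reactants: 20 2′-O-{(2Z,6E)-7-methyl-10-[(2R)-2-methyloxiran-2-yl]-3-[(trimethylsilyl)methyl]deca-2,6-dienyl} ether of 18
Product: 21 1′-methyl 6′-[2-(trimethylsilyl)ethyl] 5′-tert-butyl (2′R,3′S)-2′-O-[(4R,5R,9S,10S)-15-hydroxydrim-8(12)-en-11-yl]isocitrate (the monomer)
Conditions: MeAlCl2 (excess), CH2Cl2, high dilution, −78 °C; then H2O, aq. potassium sodium tartrate
Reagents that add atoms: none
Why: MeAlCl2 binds the oxirane oxygen, the tertiary C4–O bond breaks with backside participation of C5 of the C5=C10 alkene, the C10 cation so formed is captured by C9 of the allylsilane, and loss of the silyl group from C12 leaves the C8=C12 methylene and an aluminium 15-alkoxide that gives the free alcohol on work-up. The closest known reaction type is the epoxide-initiated, allylsilane-terminated cation–olefin polycyclisation (Stork–Eschenmoser chair–chair model). Ring A closes first, exo at the oxirane (the C4–O bond stays outside the new ring) and 6-endo-trig at C5=C10, and ring B closes last, 6-endo-trig at C8=C9. C4 is set by inversion at the (R)-oxirane carbon, C5 and C10 by anti addition across the E alkene (trans-decalin, axial C10 methyl), C9 by the alkene geometry that holds C11 trans to C7 (equatorial CH2O arm), and the sense of C5, C10 and C9 relative to C4 by the chair in which the bulky CH2O–Al arm is equatorial and only the C4 methyl meets the C10 methyl in a 1,3-diaxial contact. The step needs oxirane ionisation to outrun both the 1,2-hydride shift to the aldehyde and ionisation of the allylic C11–O bond, which the strain and tertiary character of the oxirane, the pre-folded 1,5-diene, −78 °C and enough Lewis acid to saturate the three ester carbonyls should secure. Alkene regiochemistry needs no selection, because the β-silicon effect places the cation at C8 and desilylation can give only the exocyclic isomer.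

Step 14
Reactants: 21 the monomer
Product: 22 15-O-(tert-butoxycarbonyl) derivative of 21
Conditions: Boc2O, DMAP (cat.), CH2Cl2, rt
Reagents that add atoms: di-tert-butyl dicarbonate CC(C)(C)OC(=O)OC(=O)OC(C)(C)C
Why: DMAP-catalysed carbonate formation on the only hydroxyl group masks O15 of the future unit C with a group that resists fluoride and falls together with the tert-butyl esters at the end.

Step 15
Reactants: 22 15-O-(tert-butoxycarbonyl) derivative of 21
Product: 23 unit C acid (22 with free C6′ carboxylic acid)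
Conditions: Bu4NF, THF, 0 °C → rt; cold 0.1 M HCl wash
Reagents that add atoms: none
Why: Fluoride attack on silicon triggers β-fragmentation of the 2-(trimethylsilyl)ethyl ester to ethylene and the carboxylate, and leaves the methyl and tert-butyl esters, the carbonate and the β-alkoxy ester array untouched at low temperature.

Step 16
Reactants: 23 unit C acid; 21 the monomer (as unit B alcohol)
Product: 25 protected dimer (C6′ of isocitrate C esterified with O15 of unit B; C6′ of isocitrate B still a silylethyl ester), via mixed anhydride 24 (not isolated)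
Conditions: 23, 2,4,6-Cl3C6H2COCl, Et3N, toluene, rt; then 21, DMAP, rt
Reagents that add atoms: 2,4,6-trichlorobenzoyl chloride O=C(Cl)c1c(Cl)cc(Cl)cc1Cl (carried by 24 only)
Why: Yamaguchi esterification, in which DMAP attacks the mixed anhydride only at the aliphatic carbonyl and the acylpyridinium ion acylates the primary neopentyl-type 15-OH of 21, whose own C6′ carboxyl is still blocked.

Step 17
Reactants: 25 protected dimer
Product: 26 dimer acid (free C6′ acid on isocitrate B)
Conditions: Bu4NF, THF, 0 °C → rt; cold 0.1 M HCl wash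
Reagents that add atoms: none
Why: Fluoride-induced β-fragmentation removes the single 2-(trimethylsilyl)ethyl ester, and all other esters and the carbonate are inert to fluoride.

Step 18
Reactants: 21 the monomer
Product: 28 monomer C5′ acid (15-OH free, C6′ silylethyl ester kept), via bis(trimethylsilyl) derivative 27 (not isolated)
Conditions: Me3SiOTf, 2,6-lutidine, CH2Cl2, 0 °C; then pH 4 aq. buffer/THF
Reagents that add atoms: trimethylsilyl trifluoromethanesulfonate C[Si](C)(C)OS(=O)(=O)C(F)(F)F (carried by 27 only)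
Why: Silyl-triflate-induced tert-butyl ester cleavage, in which O-silylation and E1 loss of isobutene occur at the tertiary ester only, the primary silylethyl and methyl esters cannot ionise, and the lutidine buffer keeps the C8=C12 methylene from acid-catalysed isomerisation.

Step 19
Reactants: 28 monomer C5′ acid
Product: 29 unit A alcohol: 1′,5′-dimethyl 6′-[2-(trimethylsilyl)ethyl] (2′R,3′S)-2′-O-[(4R,5R,9S,10S)-15-hydroxydrim-8(12)-en-11-yl]isocitrate
Conditions: Me3SiCHN2, toluene/MeOH, 0 °C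
Reagents that add atoms: (trimethylsilyl)diazomethane C[Si](C)(C)C=[N+]=[N-]
Why: Esterification with (trimethylsilyl)diazomethane in methanol requires protonation by the substrate and therefore methylates the carboxylic acid and not the alcohol.

Step 20
Reactants: 26 dimer acid; 29 unit A alcohol
Product: 31 fully protected trimer, via mixed anhydride 30 (not isolated)
Conditions: 26, 2,4,6-Cl3C6H2COCl, Et3N, toluene, rt; then 29, DMAP, rt
Reagents that add atoms: 2,4,6-trichlorobenzoyl chloride O=C(Cl)c1c(Cl)cc(Cl)cc1Cl (carried by 30 only)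
Why: A second Yamaguchi esterification joins the only free acid (C6′ of isocitrate B) to the only free hydroxyl (O15 of unit A) by the same acylpyridinium mechanism.

Step 21
Reactants: 31 fully protected trimer
Product: 32 trimer with free C6′ acid on isocitrate A
Conditions: Bu4NF, THF, 0 °C → rt; cold 0.1 M HCl wash
Reagents that add atoms: none
Why: Fluoride-induced β-fragmentation of the last 2-(trimethylsilyl)ethyl ester leaves the four methyl esters, the two drimanyl esters, the tert-butyl esters and the carbonate in place.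

Step 22
Reactants: 32 trimer with free C6′ acid on isocitrate A
Product: 34 target, via persilylated trimer 33 (not isolated)
Conditions: Me3SiOTf, 2,6-lutidine, CH2Cl2, 0 °C → rt; then pH 4 aq. buffer/THF
Reagents that add atoms: trimethylsilyl trifluoromethanesulfonate C[Si](C)(C)OS(=O)(=O)C(F)(F)F (carried by 33 only)
Why: Buffered silyl-triflate cleavage ionises the two tert-butyl esters and the tert-butyl carbonate with loss of isobutene, and mild hydrolysis of the silyl esters and the silyl carbonate (which loses CO2) frees three acids and the 15-OH without a Brønsted acid strong enough to move the three exocyclic alkenes.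

Compound list
1 | geranyl bromide | BrC/C=C(\C)CCC=C(C)C | starting material
2 | methyl acetoacetate | COC(=O)CC(C)=O | starting material
3 | sodium lithium dianion of methyl acetoacetate | [Na+].[Li+].COC(=O)[CH-]C(=O)[CH2-] | intermediate
4 | methyl (6E)-7,11-dimethyl-3-oxododeca-6,10-dienoate | COC(=O)CC(=O)CC/C=C(\C)CCC=C(C)C | intermediate
5 | methyl (2Z,6E)-7,11-dimethyl-3-(triflyloxy)dodeca-2,6,10-trienoate | COC(=O)/C=C(\OS(=O)(=O)C(F)(F)F)CC/C=C(\C)CCC=C(C)C | intermediate
6 | methyl (2Z,6E,10E)-12-hydroxy-7,11-dimethyl-3-(triflyloxy)dodeca-2,6,10-trienoate | COC(=O)/C=C(\OS(=O)(=O)C(F)(F)F)CC/C=C(\C)CC/C=C(\C)CO | intermediate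
7 | methyl (2Z,6E)-9-[(2S,3S)-3-(hydroxymethyl)-3-methyloxiran-2-yl]-7-methyl-3-(triflyloxy)nona-2,6-dienoate | COC(=O)/C=C(\OS(=O)(=O)C(F)(F)F)CC/C=C(\C)CC[C@@H]1O[C@@]1(C)CO | intermediate
8 | (2Z,6E,11R)-1,11,12-trihydroxy-7,11-dimethyldodeca-2,6-dien-3-yl triflate | OC/C=C(\OS(=O)(=O)C(F)(F)F)CC/C=C(\C)CCC[C@@](C)(O)CO | intermediate
9 | 12-O-tosylate of 8 | OC/C=C(\OS(=O)(=O)C(F)(F)F)CC/C=C(\C)CCC[C@@](C)(O)COS(=O)(=O)c1ccc(C)cc1 | intermediate
10 | (2Z,6E)-1-hydroxy-7-methyl-10-[(2R)-2-methyloxiran-2-yl]deca-2,6-dien-3-yl triflate | OC/C=C(\OS(=O)(=O)C(F)(F)F)CC/C=C(\C)CCC[C@]1(C)CO1 | intermediate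
11 | 1-O-mesylate of 10 | CS(=O)(=O)OC/C=C(\OS(=O)(=O)C(F)(F)F)CC/C=C(\C)CCC[C@]1(C)CO1 | intermediate
12 | (2Z,6E)-1-bromo-7-methyl-10-[(2R)-2-methyloxiran-2-yl]deca-2,6-dien-3-yl triflate | BrC/C=C(\OS(=O)(=O)C(F)(F)F)CC/C=C(\C)CCC[C@]1(C)CO1 | intermediate
13 | (R)-2,2-dimethyl-5-oxo-1,3-dioxolane-4-acetic acid | CC1(C)O[C@H](CC(=O)O)C(=O)O1 | starting material
14 | 2-(trimethylsilyl)ethyl [(4R)-2,2-dimethyl-5-oxo-1,3-dioxolan-4-yl]acetate | CC1(C)O[C@H](CC(=O)OCC[Si](C)(C)C)C(=O)O1 | intermediate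
15 | 1-methyl 4-[2-(trimethylsilyl)ethyl] (2R)-malate | O[C@@H](C(=O)OC)CC(=O)OCC[Si](C)(C)C | intermediate
16 | tert-butyl bromoacetate | CC(C)(C)OC(=O)CBr | starting material
17 | dilithium alkoxide enolate of 15 | [Li+].[Li+].[O-][C@@H](C(=O)OC)[CH-]C(=O)OCC[Si](C)(C)C | intermediate
18 | 1′-methyl 6′-[2-(trimethylsilyl)ethyl] 5′-tert-butyl (2′R,3′S)-isocitrate | O[C@@H](C(=O)OC)[C@H](CC(=O)OC(C)(C)C)C(=O)OCC[Si](C)(C)C | intermediate
19 | allylic ether of 18 with enol triflate and (R)-oxirane | C(/C=C(\OS(=O)(=O)C(F)(F)F)CC/C=C(\C)CCC[C@]1(C)CO1)O[C@@H](C(=O)OC)[C@H](CC(=O)OC(C)(C)C)C(=O)OCC[Si](C)(C)C | intermediate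
20 | allylsilane cyclisation precursor | C(/C=C(\C[Si](C)(C)C)CC/C=C(\C)CCC[C@]1(C)CO1)O[C@@H](C(=O)OC)[C@H](CC(=O)OC(C)(C)C)C(=O)OCC[Si](C)(C)C | intermediate
21 | monomer: (4R,5R,9S,10S)-15-hydroxydrim-8(12)-en-11-yl ether of 18 | C=C1CC[C@H]2[C@](C)(CO)CCC[C@]2(C)[C@H]1CO[C@@H](C(=O)OC)[C@H](CC(=O)OC(C)(C)C)C(=O)OCC[Si](C)(C)C | intermediate
22 | 15-O-Boc monomer | C=C1CC[C@H]2[C@](C)(COC(=O)OC(C)(C)C)CCC[C@]2(C)[C@H]1CO[C@@H](C(=O)OC)[C@H](CC(=O)OC(C)(C)C)C(=O)OCC[Si](C)(C)C | intermediate
23 | unit C acid | C=C1CC[C@H]2[C@](C)(COC(=O)OC(C)(C)C)CCC[C@]2(C)[C@H]1CO[C@@H](C(=O)OC)[C@H](CC(=O)OC(C)(C)C)C(=O)O | intermediate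
24 | 2,4,6-trichlorobenzoic mixed anhydride of 23 | C=C1CC[C@H]2[C@](C)(COC(=O)OC(C)(C)C)CCC[C@]2(C)[C@H]1CO[C@@H](C(=O)OC)[C@H](CC(=O)OC(C)(C)C)C(=O)OC(=O)c3c(Cl)cc(Cl)cc3Cl | intermediate
25 | protected dimer | C=C1CC[C@H]2[C@](C)(COC(=O)[C@@H](CC(=O)OC(C)(C)C)[C@@H](OC[C@H]3C(=C)CC[C@H]4[C@](C)(COC(=O)OC(C)(C)C)CCC[C@]34C)C(=O)OC)CCC[C@]2(C)[C@H]1CO[C@@H](C(=O)OC)[C@H](CC(=O)OC(C)(C)C)C(=O)OCC[Si](C)(C)C | intermediate
26 | dimer acid | C=C1CC[C@H]2[C@](C)(COC(=O)[C@@H](CC(=O)OC(C)(C)C)[C@@H](OC[C@H]3C(=C)CC[C@H]4[C@](C)(COC(=O)OC(C)(C)C)CCC[C@]34C)C(=O)OC)CCC[C@]2(C)[C@H]1CO[C@@H](C(=O)OC)[C@H](CC(=O)OC(C)(C)C)C(=O)O | intermediate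
27 | 15-O-trimethylsilyl ether, C5′ trimethylsilyl ester of the monomer | C=C1CC[C@H]2[C@](C)(CO[Si](C)(C)C)CCC[C@]2(C)[C@H]1CO[C@@H](C(=O)OC)[C@H](CC(=O)O[Si](C)(C)C)C(=O)OCC[Si](C)(C)C | intermediate
28 | monomer C5′ acid | C=C1CC[C@H]2[C@](C)(CO)CCC[C@]2(C)[C@H]1CO[C@@H](C(=O)OC)[C@H](CC(=O)O)C(=O)OCC[Si](C)(C)C | intermediate
29 | unit A alcohol | C=C1CC[C@H]2[C@](C)(CO)CCC[C@]2(C)[C@H]1CO[C@@H](C(=O)OC)[C@H](CC(=O)OC)C(=O)OCC[Si](C)(C)C | intermediate
30 | 2,4,6-trichlorobenzoic mixed anhydride of 26 | C=C1CC[C@H]2[C@](C)(COC(=O)[C@@H](CC(=O)OC(C)(C)C)[C@@H](OC[C@H]3C(=C)CC[C@H]4[C@](C)(COC(=O)OC(C)(C)C)CCC[C@]34C)C(=O)OC)CCC[C@]2(C)[C@H]1CO[C@@H](C(=O)OC)[C@H](CC(=O)OC(C)(C)C)C(=O)OC(=O)c5c(Cl)cc(Cl)cc5Cl | intermediate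
31 | fully protected trimer | C=C1CC[C@H]2[C@](C)(COC(=O)[C@@H](CC(=O)OC(C)(C)C)[C@@H](OC[C@H]3C(=C)CC[C@H]4[C@](C)(COC(=O)[C@@H](CC(=O)OC(C)(C)C)[C@@H](OC[C@H]5C(=C)CC[C@H]6[C@](C)(COC(=O)OC(C)(C)C)CCC[C@]56C)C(=O)OC)CCC[C@]34C)C(=O)OC)CCC[C@]2(C)[C@H]1CO[C@@H](C(=O)OC)[C@H](CC(=O)OC)C(=O)OCC[Si](C)(C)C | intermediate
32 | trimer with free C6′ acid on isocitrate A | C=C1CC[C@H]2[C@](C)(COC(=O)[C@@H](CC(=O)OC(C)(C)C)[C@@H](OC[C@H]3C(=C)CC[C@H]4[C@](C)(COC(=O)[C@@H](CC(=O)OC(C)(C)C)[C@@H](OC[C@H]5C(=C)CC[C@H]6[C@](C)(COC(=O)OC(C)(C)C)CCC[C@]56C)C(=O)OC)CCC[C@]34C)C(=O)OC)CCC[C@]2(C)[C@H]1CO[C@@H](C(=O)OC)[C@H](CC(=O)OC)C(=O)O | intermediate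
33 | persilylated trimer (three silyl esters, one silyl carbonate) | C=C1CC[C@H]2[C@](C)(COC(=O)[C@@H](CC(=O)O[Si](C)(C)C)[C@@H](OC[C@H]3C(=C)CC[C@H]4[C@](C)(COC(=O)[C@@H](CC(=O)O[Si](C)(C)C)[C@@H](OC[C@H]5C(=C)CC[C@H]6[C@](C)(COC(=O)O[Si](C)(C)C)CCC[C@]56C)C(=O)OC)CCC[C@]34C)C(=O)OC)CCC[C@]2(C)[C@H]1CO[C@@H](C(=O)OC)[C@H](CC(=O)OC)C(=O)O[Si](C)(C)C | intermediate
34 | target | C=C1CC[C@H]2[C@](C)(COC(=O)[C@@H](CC(=O)O)[C@@H](OC[C@H]3C(=C)CC[C@H]4[C@](C)(COC(=O)[C@@H](CC(=O)O)[C@@H](OC[C@H]5C(=C)CC[C@H]6[C@](C)(CO)CCC[C@]56C)C(=O)OC)CCC[C@]34C)C(=O)OC)CCC[C@]2(C)[C@H]1CO[C@@H](C(=O)OC)[C@H](CC(=O)OC)C(=O)O | target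

Total step count: 22.
Longest linear sequence: 17 steps (1–7, 11–17, 20–22).

Steps most likely to fail

1. Step 13.
- What may go wrong: the ionised oxirane may collapse by a 1,2-hydride shift before C5=C10 engages. The two chair arrays (CH2O–Al arm equatorial or axial) may be poorly discriminated. The Lewis acid may also ionise the allylic ether with loss of silicon.
- Principle of the fallback: it replaces the exocyclic oxirane by the classical in-ring initiator, sets out from 7 and comes back at 21.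
- From 7 to the new precursor: compound 7 is silylated (t-BuMe2SiCl, imidazole) to the silyl ether F1. This is reduced at the ester only (i-Bu2AlH, −78 °C) to the allylic alcohol F2 and brominated (CBr4, PPh3) to the allylic bromide F3. Joining to 18 with Ag2O gives the ether F4, and coupling with Me3SiCH2ZnCl under Pd(PPh3)4 gives the allylsilane F5.
- Cyclisation: MeAlCl2 at −78 °C then opens the trisubstituted oxirane at C4 while C3–O stays on the ring. The trans relation of C15 and C2 in the oxirane forces C15 equatorial stereospecifically, and the (S)-C3 centre fixes the absolute sense, which should give the 3β-alcohol F6.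
- Return to the route: Barton–McCombie deoxygenation through the imidazolylthiocarbonate F7 (1,1′-thiocarbonyldiimidazole, then Bu3SnH, AIBN) gives the 15-O-silyl monomer F8. HF·pyridine then frees 21.

2. Step 11.
- What may go wrong: O-alkylation of a hindered, weakly nucleophilic hydroxyl may be slow, with competing lactonisation onto an ester or base-induced β-elimination in the isocitrate.
- Fallback: it activates the allylic alcohol instead of using a halide, sets out from 10 and comes back at 19. Compound 10 is converted with Ph2PCl and Et3N into the allyl diphenylphosphinite F9. This is combined with 18 and 2,3,5,6-tetrafluoro-1,4-benzoquinone in CH2Cl2 (Mukaiyama oxidation–reduction condensation). The alkoxyphosphonium ion is displaced by the hydroxyl of 18 under neutral conditions to give 19.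

3. Step 5.
- What may go wrong: hydride may be delivered to the quaternary oxirane carbon, or the Lewis acidic hydride may open the oxirane unselectively, which would erode the C4 stereocentre or give the 1,3-diol.
- Fallback: it separates the two reductions and replaces hydride opening by a heteroatom opening, sets out from 7 and comes back at 8. Ti(OiPr)4-mediated opening of 7 with PhSH at C3 gives the sulfide diol F10. Radical desulfurisation (Bu3SnH, AIBN) gives the diol ester F11, and i-Bu2AlH at −78 °C reduces only the ester to give 8.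

Further compounds
F1 | step 13 | tert-butyldimethylsilyl ether of 7 | COC(=O)/C=C(\OS(=O)(=O)C(F)(F)F)CC/C=C(\C)CC[C@@H]1O[C@@]1(C)CO[Si](C)(C)C(C)(C)C
F2 | step 13 | allylic alcohol from F1 | OC/C=C(\OS(=O)(=O)C(F)(F)F)CC/C=C(\C)CC[C@@H]1O[C@@]1(C)CO[Si](C)(C)C(C)(C)C
F3 | step 13 | allylic bromide from F2 | BrC/C=C(\OS(=O)(=O)C(F)(F)F)CC/C=C(\C)CC[C@@H]1O[C@@]1(C)CO[Si](C)(C)C(C)(C)C
F4 | step 13 | ether of 18 with F3 | C(/C=C(\OS(=O)(=O)C(F)(F)F)CC/C=C(\C)CC[C@@H]1O[C@@]1(C)CO[Si](C)(C)C(C)(C)C)O[C@@H](C(=O)OC)[C@H](CC(=O)OC(C)(C)C)C(=O)OCC[Si](C)(C)C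
F5 | step 13 | allylsilane with trisubstituted (3S,4S)-oxirane | C(/C=C(\C[Si](C)(C)C)CC/C=C(\C)CC[C@@H]1O[C@@]1(C)CO[Si](C)(C)C(C)(C)C)O[C@@H](C(=O)OC)[C@H](CC(=O)OC(C)(C)C)C(=O)OCC[Si](C)(C)C
F6 | step 13 | 3β-hydroxy-15-O-silyl monomer | C=C1CC[C@H]2[C@](C)(CO[Si](C)(C)C(C)(C)C)[C@@H](O)CC[C@]2(C)[C@H]1CO[C@@H](C(=O)OC)[C@H](CC(=O)OC(C)(C)C)C(=O)OCC[Si](C)(C)C
F7 | step 13 | 3-O-(imidazol-1-ylthiocarbonyl) derivative of F6 | C=C1CC[C@H]2[C@](C)(CO[Si](C)(C)C(C)(C)C)[C@@H](OC(=S)n3ccnc3)CC[C@]2(C)[C@H]1CO[C@@H](C(=O)OC)[C@H](CC(=O)OC(C)(C)C)C(=O)OCC[Si](C)(C)C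
F8 | step 13 | 15-O-tert-butyldimethylsilyl monomer | C=C1CC[C@H]2[C@](C)(CO[Si](C)(C)C(C)(C)C)CCC[C@]2(C)[C@H]1CO[C@@H](C(=O)OC)[C@H](CC(=O)OC(C)(C)C)C(=O)OCC[Si](C)(C)C
F9 | step 11 | diphenylphosphinite of 10 | C(/C=C(\OS(=O)(=O)C(F)(F)F)CC/C=C(\C)CCC[C@]1(C)CO1)OP(c2ccccc2)c3ccccc3
F10 | step 5 | methyl (2Z,6E,10R,11S)-11,12-dihydroxy-7,11-dimethyl-10-(phenylsulfanyl)-3-(triflyloxy)dodeca-2,6-dienoate | COC(=O)/C=C(\OS(=O)(=O)C(F)(F)F)CC/C=C(\C)CC[C@@H](Sc1ccccc1)[C@@](C)(O)CO
F11 | step 5 | methyl (2Z,6E,11R)-11,12-dihydroxy-7,11-dimethyl-3-(triflyloxy)dodeca-2,6-dienoate | COC(=O)/C=C(\OS(=O)(=O)C(F)(F)F)CC/C=C(\C)CCC[C@@](C)(O)CO
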